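The route rests on cutting the bond between C2 of flavanone ring C and its 4-methoxyphenyl group. C2 is the only stereocentre; it lies beta to the C4 carbonyl and carries O1, so it maps onto the C2=C3–C4=O enone of a 2-unsubstituted chromone. A chiral divalent palladium catalyst adds 4-methoxyphenylboronic acid to that enone, attaching the aryl ring and fixing the 2S configuration in one operation, after all base-mediated chemistry is finished. The precursor is an achiral, tetra-O-benzylated biaryl in which a 5,7-dioxygenated chromone is joined through C6 to C3' of a preformed flavone, whose own C2 is aryl-substituted and therefore unreactive.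

Key step: step 9

Remark: the facial preference known for the (S)-configured tert-butyl pyridine-oxazoline ligand on cyclic enones (beta-carbon formed as R) is assumed to carry over to chromones, which by the sequence rules makes the (R)-ligand the one that leads to 2S; the sense is to be verified on 5,7-bis(benzyloxy)chromone before material is committed, and the antipodal ligand used if it proves opposite.

Step 1
Reactants: 1 2,4,6-trihydroxyacetophenone
Product: 2 4,6-bis(benzyloxy)-2-hydroxyacetophenone
Conditions: BnBr (2.05 equiv), K2CO3 (2.2 equiv), DMF, rt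
Reagents that add atoms: benzyl bromide, BrCc1ccccc1
Why: Williamson etherification in which the 4-OH and one ortho OH are alkylated, while the last ortho OH stays locked in a hydrogen bond to the acetyl carbonyl and is spared when benzyl bromide is limited to two equivalents.

Step 2
Reactants: 2 4,6-bis(benzyloxy)-2-hydroxyacetophenone; 3 3-bromo-4-methoxybenzaldehyde
Product: 4 (E)-1-[2,4-bis(benzyloxy)-6-hydroxyphenyl]-3-(3-bromo-4-methoxyphenyl)prop-2-en-1-one
Conditions: KOH (50% aq.), EtOH–THF, rt, then dilute HCl
Reagents that add atoms: none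
Why: Claisen–Schmidt condensation in which the acetophenone enolate adds to the non-enolisable aldehyde and the aldol dehydrates to the conjugated E-enone, the aryl bromide and benzyl ethers being inert to hydroxide at room temperature.

Step 3
Reactants: 4 (E)-2'-hydroxychalcone bearing the aryl bromide
Product: 6 5,7-bis(benzyloxy)-3'-bromo-4'-methoxyflavone, via racemic bromoflavanone 5 (not isolated)
Conditions: I2 (10 mol%), DMSO, 130 °C
Reagents that add atoms: none
Why: Iodine-catalysed oxidative cyclisation in which the 2'-hydroxychalcone closes by oxa-Michael addition to the flavanone, which is alpha-iodinated and loses HI to give the flavone, while DMSO reoxidises HI to iodine.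

Step 4
Reactants: 6 5,7-bis(benzyloxy)-3'-bromo-4'-methoxyflavone
Product: 7 5,7-bis(benzyloxy)-4'-methoxy-3'-(4,4,5,5-tetramethyl-1,3,2-dioxaborolan-2-yl)flavone
Conditions: B2pin2 (1.3 equiv), PdCl2(dppf) (5 mol%), KOAc (3 equiv), 1,4-dioxane, 90 °C
Reagents that add atoms: bis(pinacolato)diboron, CC1(C)OB(OC1(C)C)B1OC(C)(C)C(C)(C)O1
Why: Miyaura borylation by oxidative addition of the aryl bromide to zerovalent palladium, acetate-assisted transmetalation from the diboron and reductive elimination, with KOAc too weak a base to trigger Suzuki homocoupling or harm the flavone.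

Step 5
Reactants: 8 5,7-dihydroxychromone
Product: 9 7-(benzyloxy)-5-hydroxychromone
Conditions: BnBr (1.05 equiv), K2CO3 (1.1 equiv), acetone, reflux
Reagents that add atoms: benzyl bromide, BrCc1ccccc1
Why: Williamson etherification selective for the more acidic, non-chelated 7-OH, because the 5-OH is hydrogen-bonded to C4=O and is not alkylated by one equivalent of benzyl bromide with a mild base.

Step 6
Reactants: 9 7-(benzyloxy)-5-hydroxychromone
Product: 10 7-(benzyloxy)-5-hydroxy-6-iodochromone
Conditions: BnMe3N+ ICl2− (1.05 equiv), CaCO3, CH2Cl2–MeOH, rt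
Reagents that add atoms: benzyltrimethylammonium dichloroiodate, C[N+](C)(C)Cc1ccccc1.Cl[I-]Cl
Why: Electrophilic aromatic iodination which, with the 5-OH chelated to C4=O, should occur at C6 between the free phenol and the 7-benzyloxy group, as is known for 5-hydroxy-7-alkoxyflavones with this reagent, while CaCO3 scavenges HCl so that the pyranone and the benzyl ether are untouched.

Step 7
Reactants: 10 7-(benzyloxy)-5-hydroxy-6-iodochromone
Product: 11 5,7-bis(benzyloxy)-6-iodochromone
Conditions: BnBr (1.5 equiv), K2CO3 (2 equiv), DMF, 60 °C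
Reagents that add atoms: benzyl bromide, BrCc1ccccc1
Why: Williamson etherification of the chelated, hindered 5-OH, which needs a dipolar aprotic solvent and warming, under a carbonate base that is not nucleophilic enough to open the 2-unsubstituted pyranone or disturb the aryl iodide.

Step 8
Reactants: 7 flavone 3'-pinacol boronate; 11 5,7-bis(benzyloxy)-6-iodochromone
Product: 12 5,7-bis(benzyloxy)-6-{5-[5,7-bis(benzyloxy)-4-oxo-4H-chromen-2-yl]-2-methoxyphenyl}chromone (achiral chromone–flavone biaryl)
Conditions: Pd(OAc)2 (5 mol%), SPhos (10 mol%), K3PO4 (3 equiv), toluene–H2O 10:1, 90 °C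
Reagents that add atoms: none
Why: Suzuki–Miyaura coupling in which the bulky, electron-rich biarylphosphine drives oxidative addition of the doubly ortho-substituted iodide and reductive elimination of the tri-ortho-substituted biaryl, while phosphate with little water activates the boronate without opening the chromone.

Step 9
Reactants: 12 chromone–flavone biaryl; 13 4-methoxyphenylboronic acid
Product: 14 (2S)-5,7-bis(benzyloxy)-6-{5-[5,7-bis(benzyloxy)-4-oxo-4H-chromen-2-yl]-2-methoxyphenyl}-2-(4-methoxyphenyl)chroman-4-one
Conditions: 13 (2.5 equiv), Pd(OCOCF3)2 (10 mol%), (R)-4-tert-butyl-2-(pyridin-2-yl)-4,5-dihydrooxazole (12 mol%), NH4PF6 (30 mol%), H2O (5 equiv), ClCH2CH2Cl, 60 °C, under air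
Reagents that add atoms: none
Why: The boronic acid transmetalates to the cationic ligand-bound divalent palladium, the aryl–palladium species inserts the chromone C2=C3 bond with the aryl going to C2, and water protonates the resulting palladium enolate, releasing the flavanone and the catalyst with no change of oxidation state. The closest known reaction type is the palladium-catalysed enantioselective conjugate addition of arylboronic acids to 2-unsubstituted chromones and cyclic enones with pyridine-oxazoline ligands. No ring is closed, since the chromone pyranone simply becomes ring C of the flavanone. The new C2 stereocentre is controlled by the tert-butyl group of the ligand, which shields one enantioface of the bound enone during insertion, and the (R)-ligand is chosen so that the aryl arrives on the face that gives 2S. The step needs chemoselectivity for the chromone over the flavone, which follows from the flavone C2 being fully substituted, hindered and aryl-conjugated, while the reacting C2–H terminus lies far from the crowded biaryl axis at C6. The near-neutral medium keeps the new centre clear of retro-oxa-Michael opening, though the electron-rich 5,7-dialkoxy pattern may call for a higher loading or temperature.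

Step 10
Reactants: 14 tetra-O-benzyl (2S)-flavanone–flavone
Product: 15 (2S)-5,7-dihydroxy-6-[5-(5,7-dihydroxy-4-oxo-4H-chromen-2-yl)-2-methoxyphenyl]-2-(4-methoxyphenyl)chroman-4-one (target CNP0081547.1)
Conditions: H2 (1 atm), Pd/C (10 wt% Pd), EtOAc–MeOH 1:1, rt, stopped as soon as debenzylation is complete
Reagents that add atoms: none
Why: Heterogeneous hydrogenolysis of the four aryl benzyl ethers under neutral conditions at room temperature should leave the methyl ethers, the aryl ketone, the flavone C2=C3 bond and the ring C2–O1 bond intact and, being base-free, cannot scramble C2 by ring opening.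

Compound list
1 | 2,4,6-trihydroxyacetophenone | CC(=O)c1c(O)cc(O)cc1O | starting material
2 | 4,6-bis(benzyloxy)-2-hydroxyacetophenone | CC(=O)c1c(O)cc(OCc2ccccc2)cc1OCc1ccccc1 | intermediate
3 | 3-bromo-4-methoxybenzaldehyde | COc1ccc(C=O)cc1Br | starting material
4 | (E)-1-[2,4-bis(benzyloxy)-6-hydroxyphenyl]-3-(3-bromo-4-methoxyphenyl)prop-2-en-1-one | O=C(/C=C/c1ccc(OC)c(Br)c1)c1c(O)cc(OCc2ccccc2)cc1OCc1ccccc1 | intermediate
5 | racemic 5,7-bis(benzyloxy)-2-(3-bromo-4-methoxyphenyl)chroman-4-one (formed in the flask in step 3) | COc1ccc(C2CC(=O)c3c(OCc4ccccc4)cc(OCc4ccccc4)cc3O2)cc1Br | intermediate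
6 | 5,7-bis(benzyloxy)-3'-bromo-4'-methoxyflavone | COc1ccc(-c2cc(=O)c3c(OCc4ccccc4)cc(OCc4ccccc4)cc3o2)cc1Br | intermediate
7 | 5,7-bis(benzyloxy)-4'-methoxy-3'-(4,4,5,5-tetramethyl-1,3,2-dioxaborolan-2-yl)flavone | COc1ccc(-c2cc(=O)c3c(OCc4ccccc4)cc(OCc4ccccc4)cc3o2)cc1B1OC(C)(C)C(C)(C)O1 | intermediate
8 | 5,7-dihydroxychromone | O=c1ccoc2cc(O)cc(O)c12 | starting material
9 | 7-(benzyloxy)-5-hydroxychromone | O=c1ccoc2cc(OCc3ccccc3)cc(O)c12 | intermediate
10 | 7-(benzyloxy)-5-hydroxy-6-iodochromone | O=c1ccoc2cc(OCc3ccccc3)c(I)c(O)c12 | intermediate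
11 | 5,7-bis(benzyloxy)-6-iodochromone | O=c1ccoc2cc(OCc3ccccc3)c(I)c(OCc3ccccc3)c12 | intermediate
12 | 5,7-bis(benzyloxy)-6-{5-[5,7-bis(benzyloxy)-4-oxo-4H-chromen-2-yl]-2-methoxyphenyl}chromone | COc1ccc(-c2cc(=O)c3c(OCc4ccccc4)cc(OCc4ccccc4)cc3o2)cc1-c1c(OCc2ccccc2)cc2occc(=O)c2c1OCc1ccccc1 | intermediate
13 | 4-methoxyphenylboronic acid | COc1ccc(B(O)O)cc1 | starting material
14 | (2S)-5,7-bis(benzyloxy)-6-{5-[5,7-bis(benzyloxy)-4-oxo-4H-chromen-2-yl]-2-methoxyphenyl}-2-(4-methoxyphenyl)chroman-4-one | COc1ccc([C@@H]2CC(=O)c3c(cc(OCc4ccccc4)c(-c4cc(-c5cc(=O)c6c(OCc7ccccc7)cc(OCc7ccccc7)cc6o5)ccc4OC)c3OCc3ccccc3)O2)cc1 | intermediate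
15 | (2S)-5,7-dihydroxy-6-[5-(5,7-dihydroxy-4-oxo-4H-chromen-2-yl)-2-methoxyphenyl]-2-(4-methoxyphenyl)chroman-4-one, CNP0081547.1 | COc1ccc([C@@H]2CC(=O)c3c(cc(O)c(-c4cc(-c5cc(=O)c6c(O)cc(O)cc6o5)ccc4OC)c3O)O2)cc1 | target

Total step count: 10.
Longest linear sequence: 7 steps (steps 1, 2, 3, 4, 8, 9, 10). The chromone branch (steps 5 to 7) joins at step 8.

Steps most likely to fail

Step 9. The ring A oxygen donors lower the electrophilicity of C2 and the C6 aryl group crowds the catalyst, so insertion may be slow or the enantioface discrimination insufficient. Fallback: setting out from 12 and 13, the addition is run with an achiral, more active catalyst, Pd(OCOCF3)2 with 2,2'-bipyridine in aqueous ClCH2CH2Cl at 60 °C, which should give the racemic tetra-O-benzyl flavanone–flavone F1. Preparative chromatography on a chiral stationary phase with a neutral eluent should then deliver the 2S enantiomer, which is 14, and set aside the 2R enantiomer F2. The route resumes at 14.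

Step 8. Transmetalation onto the doubly ortho-substituted arylpalladium iodide may be slow enough for protodeboronation of the ortho-methoxy boronate and hydroxide-induced opening of the chromone pyranone to take over. Fallback: setting out from bromide 6, stannylation with Me3SnSnMe3 and Pd(PPh3)4 in toluene at 110 °C should give the flavone 3'-trimethylstannane F3. A base-free Stille coupling of this with iodide 11 (Pd(PPh3)4, CuI, CsF, DMF, 50 °C) should form the same biaryl bond and return to the route at 12.

Step 10. Prolonged exposure needed for the two hindered 5-O-benzyl ethers may lead to over-reduction, either saturation of the flavone C2=C3 bond or hydrogenolytic opening of the benzylic C2–O1 bond of ring C. Fallback: setting out from 12, the benzyl groups are removed before the stereocentre exists. BCl3 with pentamethylbenzene as cation scavenger in CH2Cl2 at −78 to 0 °C should give the tetraphenol chromone–flavone F4. Ac2O, pyridine and DMAP should convert this into the chromone–flavone tetraacetate F5. Conjugate addition of 13 under the conditions of step 9 should then give the (2S)-flavanone–flavone tetraacetate F6; the acetoxy groups also make C2 more electrophilic. Acid-catalysed methanolysis (HCl in MeOH, rt), which uses neither hydrogen nor base, should release the target, returning to the route at 15.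

Further compounds
F1 | step 9 | racemic 5,7-bis(benzyloxy)-6-{5-[5,7-bis(benzyloxy)-4-oxo-4H-chromen-2-yl]-2-methoxyphenyl}-2-(4-methoxyphenyl)chroman-4-one | COc1ccc(C2CC(=O)c3c(cc(OCc4ccccc4)c(-c4cc(-c5cc(=O)c6c(OCc7ccccc7)cc(OCc7ccccc7)cc6o5)ccc4OC)c3OCc3ccccc3)O2)cc1
F2 | step 9 | (2R)-5,7-bis(benzyloxy)-6-{5-[5,7-bis(benzyloxy)-4-oxo-4H-chromen-2-yl]-2-methoxyphenyl}-2-(4-methoxyphenyl)chroman-4-one | COc1ccc([C@H]2CC(=O)c3c(cc(OCc4ccccc4)c(-c4cc(-c5cc(=O)c6c(OCc7ccccc7)cc(OCc7ccccc7)cc6o5)ccc4OC)c3OCc3ccccc3)O2)cc1
F3 | step 8 | 5,7-bis(benzyloxy)-4'-methoxy-3'-(trimethylstannyl)flavone | COc1ccc(-c2cc(=O)c3c(OCc4ccccc4)cc(OCc4ccccc4)cc3o2)cc1[Sn](C)(C)C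
F4 | step 10 | 5,7-dihydroxy-6-[5-(5,7-dihydroxy-4-oxo-4H-chromen-2-yl)-2-methoxyphenyl]chromone | COc1ccc(-c2cc(=O)c3c(O)cc(O)cc3o2)cc1-c1c(O)cc2occc(=O)c2c1O
F5 | step 10 | 5,7-diacetoxy-6-[5-(5,7-diacetoxy-4-oxo-4H-chromen-2-yl)-2-methoxyphenyl]chromone | COc1ccc(-c2cc(=O)c3c(OC(C)=O)cc(OC(C)=O)cc3o2)cc1-c1c(OC(C)=O)cc2occc(=O)c2c1OC(C)=O
F6 | step 10 | (2S)-5,7-diacetoxy-6-[5-(5,7-diacetoxy-4-oxo-4H-chromen-2-yl)-2-methoxyphenyl]-2-(4-methoxyphenyl)chroman-4-one | COc1ccc([C@@H]2CC(=O)c3c(cc(OC(C)=O)c(-c4cc(-c5cc(=O)c6c(OC(C)=O)cc(OC(C)=O)cc6o5)ccc4OC)c3OC(C)=O)O2)cc1
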